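## The problem

The target 16, (3S,5S)-1-(4-hydroxy-3-methoxyphenyl)-7-(4-hydroxy-3,5-dimethoxyphenyl)heptane-3,5-diol, is a linear diarylheptanoid. No ring has to be closed: ring A (guaiacyl, on C1) and ring B (syringyl, on C7) can be bought fully substituted, and the task is to build the seven-carbon chain between them. The chain holds two stereocentres, C3 and C5, both S, as an anti-1,3-diol. Being 1,3-related, either carbinol could direct the formation of the other (for example by anti-selective reduction of a β-hydroxy ketone), but the first would still need its own source, so it is more economical to set both at once. The two ends of the molecule differ only by one methoxy group on ring B, so any plan that grows the chain from both ends must tell two nearly identical arms apart. The free phenols, the syringol above all, are acidic, easily oxidised and incompatible with organometallic reagents; they must stay masked to the last step, and the unmasking must spare the secondary alcohols, which is helped by neither carbinol being benzylic. The enabling feature is that the core C2–C3–C4–C5–C6 with its two oxygens is C2-symmetric, and the bonds C1–C2 and C6–C7 that join it to the two different arms lie outside the stereogenic region and next to benzylic carbons. The core can therefore be an enantiopure bis-electrophile with homotopic ends, and the arms two benzylic nucleophiles.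

## Retrosynthesis

**16 ⇒ 15.** The last operation should only uncover the two phenols, so the two O–CH2Ph bonds are cut and the target is traced back to the bis-benzyl ether 15. Benzyl is preferred to its neighbours: a silyl ether is at risk towards hydroxide and benzylic organomagnesium reagents, an acetal would need acid next to a 1,3-diol, and a methyl ether could not be told from the three methoxy groups that must stay. Compound 15 is no simpler in skeleton, but it has no acidic or oxidisable group. The forward step must cleave two aryl benzyl ethers and nothing else, which is safe because C3 and C5 are not benzylic.

**15 ⇒ 3 + 8 + 13 (through 14).** The chain is cut at C1–C2 and C6–C7. Of the neighbouring cuts, one at C2–C3/C5–C6 would create a stereocentre in each bond-forming event and so require two separate asymmetric carbonyl additions, and one at C3–C4/C4–C5 would leave both stereocentres to a later reduction on the whole skeleton. The outer cut is stereochemically silent: the complete stereodiad comes in the five-carbon bis-epoxide 3, and the arms are the benzylic Grignard reagents 8 and 13, which differ by one methoxy group. The forward reaction must attack only the CH2 terminus of each oxirane, must not break the C–O bonds at the stereocentres, and must place one arm of each kind. Copper catalysis provides the first two. The third is not encoded in the substrate: the ends of 3 are homotopic, so only one mono-adduct (14, kept in the flask) exists, but nothing stops the first reagent from opening both rings. Order of addition and stoichiometry must do this, and the two symmetric bis-adducts are accepted as separable by-products.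

**3 ⇒ 2 ⇒ 1.** Each oxirane of 3 is opened at its O–CH2 bond to a chlorohydrin, giving the dichlorodiol 2, and removal of the two carbinol C–H bonds leads to the achiral diketone 1. Compared with a chiral-pool source or two separate asymmetric oxidations, this sets both stereocentres in one catalytic hydrogenation and passes through a crystalline diol whose purity can be raised before any arene is committed. The forward steps must reduce both carbonyls with anti and absolute control without loss of chloride, then close both rings with base with retention of configuration.

**8 ⇒ 7 ⇒ 6 ⇒ 5 ⇒ 4 and 13 ⇒ 12 ⇒ 11 ⇒ 10 ⇒ 9.** The C–Mg bond of 8 comes from the C–Cl bond of chloride 7, and likewise 13 from 12. Chloride is chosen over bromide because bromide raises the rates of Wurtz coupling and of halohydrin formation in the epoxide opening. The chlorides come from the benzylic alcohols 6 and 11, these from the aldehydes 5 and 10, and these by O-benzylation from vanillin 4 and syringaldehyde 9. These are the cheapest commercial carriers of the two ring patterns and already hold the benzylic carbon. All of these are routine interconversions; only the magnesium insertion is demanding.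

## Roads not taken

Alternative 1: The cut runs through ring B itself, at its C2–C3 and C5–C6 bonds, so that the syringyl ring is made last.
- Forward key step: the potassium enolate of 1,3-dimethoxyacetone A3 would condense twice with the aminoacrolein A2, a 3-(dimethylamino)-2-alkylprop-2-enal whose alkyl group is the whole acetonide-protected chain with ring A attached. Twofold elimination (of the amino group and of the carbonyl oxygen) would aromatise the new carbocycle to the 2,6-dimethoxyphenol A1, the acetonide of the mono-benzyl ether of the diol.
- Merits: the two arms can never be confused, the syringol arrives unprotected while the other phenol stays benzylated, and ring B could be varied late.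
- Weak points: it builds a benzene ring that is sold as syringaldehyde 9. It leaves the stereodiad to separate, earlier chemistry. A2 needs formylation chemistry on an aldehyde that carries an acid-labile acetonide. The linear sequence is much longer.
- Comparison: on arm differentiation this road is better than the plan adopted here, which accepts a statistical loss. The adopted plan sets against that its brevity, the purchase of both rings, and the delivery of chain and stereochemistry by one small block.

Alternative 2: No C–C bond but the C3–O and C4–O bonds of an oxirane define the key step.
- Forward key step: the racemic (E)-allylic alcohol A4 (carbinol at C5, alkene at C3=C4, both arms in place) would undergo Sharpless kinetic resolution in the L-(+)-tartrate series. The (5S) enantiomer would be epoxidised to the erythro epoxy alcohol A5, and hydride delivery to C4 would then give 15.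
- Merits: the arms are joined one after the other by ordinary carbonyl chemistry, so symmetric by-products cannot form. The waste is the unreacted enantiomer of A4, which is easy to separate from A5. No benzylic organomagnesium reagent is needed.
- Weak points: at best half of a fully assembled skeleton is discarded. Because the epoxide and not the recovered alcohol is wanted, its enantiomeric purity falls as conversion rises, so the reaction must be stopped early. A4 needs two C–C bond formations from longer arene building blocks. The C3 centre depends on the regiochemistry of the hydride opening.
- Comparison: both plans have a ceiling near one half in the key step. The adopted plan loses cheap fragments in one flask and takes its configuration from an enantiopure, recrystallised precursor; this road loses advanced material and its optical purity depends on conversion. It is better in one respect: product and waste are easier to separate than three homologous diols.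

Alternative 3: The cut is at C3–C4 and C4–C5; malonic acid A9 supplies C4 and the arms come as the 3-arylpropanoyl imidazolides A7 (guaiacyl) and A8 (syringyl).
- Forward key step: as its magnesium enolate, A9 would be C-acylated by A7, decarboxylate, be acylated again by A8 and decarboxylate a second time to the 3,5-diketone A6. An asymmetric 1,3-diketone hydrogenation with the catalyst type of step 1 would then give 15.
- Merits: it is biomimetic and convergent and uses no halide and no benzylic organometallic reagent. The arms are told apart by the order of acylation and not by statistics, and both stereocentres are set on the complete skeleton in one catalytic step. If the double acylation were reliable, this road would equal or surpass the adopted one in material economy.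
- Weak points: that reliability is the open question. After the first decarboxylation the β-keto acid enolate can be protonated and decarboxylate to a methyl ketone before it meets A8, acyl exchange leads to symmetric diketones, and O-acylation competes. A7 and A8 each need a chain extension, an alkene reduction that must spare or precede the benzyl ether, and an activation. The asymmetric hydrogenation comes last, on a fully enolised lipophilic diketone, with no assured crystalline checkpoint.
- Comparison: the adopted plan sets against it a C–C bond-forming reaction type that is established on this bis-epoxide, and optical purity secured at a two-step, recrystallisable stage.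

Key step: step 11

Assumption: 1,5-dichloropentane-2,4-dione (1) is taken as a catalogue chemical.
Assumption: the (S) ligand is assigned to the (2R,4R) series by carrying over the facial sense known for pentane-2,4-dione and 4-chloroacetoacetates (the descriptor inverts because CH2Cl outranks the inner CH2); the sign of rotation of 3 is checked once and the (R) ligand is used instead if it is opposite.

## Route

Step 1
Reactants: 1 1,5-dichloropentane-2,4-dione
Product: 2 (2R,4R)-1,5-dichloropentane-2,4-diol
Conditions: H2 (85 bar), RuCl2[(S)-BINAP] (0.2 mol%), MeOH, 90 °C, short reaction time; recrystallisation
Reagents that add atoms: none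
Why: Noyori asymmetric hydrogenation of a 1,3-diketone: the substrate binds divalent ruthenium through its two oxygen atoms and the BINAP ligand chooses the carbonyl face in the first reduction and again in the second, so the anti, C2-symmetric diol should be the main product with both new stereocentres set by the ligand alone. The elevated temperature follows the practice for 4-chloro-3-oxo esters, where it favours the oxygen-chelated pathway over competing chloride coordination, and recrystallisation of the crystalline diol is expected to remove the syn (meso) diol and the minor enantiomer.

Step 2
Reactants: 2 (2R,4R)-1,5-dichloropentane-2,4-diol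
Product: 3 (2R,4R)-1,2:4,5-diepoxypentane
Conditions: KOH (powdered, 4 equiv.), Et2O, 23 °C; distillation
Reagents that add atoms: none
Why: Twofold intramolecular Williamson etherification (3-exo-tet): each alkoxide displaces the neighbouring primary chloride, the C–O bonds at the stereocentres are not broken, and configuration and descriptors are retained. The volatile, water-soluble product is isolated by distillation and not by aqueous work-up.

Step 3
Reactants: 4 vanillin (4-hydroxy-3-methoxybenzaldehyde)
Product: 5 4-benzyloxy-3-methoxybenzaldehyde
Conditions: BnBr (1.1 equiv.), K2CO3 (1.5 equiv.), DMF, 60 °C
Reagents that add atoms: benzyl bromide, BrCc1ccccc1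
Why: Williamson ether synthesis: the phenol, acidified by the para formyl group, is deprotonated by K2CO3 and alkylated by benzyl bromide, while the aldehyde does not react under these conditions.

Step 4
Reactants: 5 4-benzyloxy-3-methoxybenzaldehyde
Product: 6 (4-benzyloxy-3-methoxyphenyl)methanol
Conditions: NaBH4 (0.6 equiv.), MeOH–THF, 0 °C
Reagents that add atoms: none
Why: Borohydride reduction of an aromatic aldehyde to the benzylic alcohol; the aryl benzyl ether and the methoxy group are inert to NaBH4.

Step 5
Reactants: 6 (4-benzyloxy-3-methoxyphenyl)methanol
Product: 7 4-benzyloxy-3-methoxybenzyl chloride
Conditions: SOCl2 (1.2 equiv.), CH2Cl2, 0 to 23 °C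
Reagents that add atoms: thionyl chloride, O=S(Cl)Cl
Why: Deoxychlorination of an electron-rich benzylic alcohol with SOCl2, fast at 0 °C because the alkoxy groups stabilise positive charge at the benzylic carbon. The aryl benzyl ether withstands the HCl released at this temperature, and the crystalline chloride is dried and used without long storage.

Step 6
Reactants: 7 4-benzyloxy-3-methoxybenzyl chloride
Product: 8 4-benzyloxy-3-methoxybenzylmagnesium chloride (titrated THF solution, used directly)
Conditions: Mg turnings (3 equiv.), THF, start at 23 °C, then 0 °C, slow addition of 7 (final 0.25 M); titration
Reagents that add atoms: magnesium, [Mg]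
Why: Grignard reagent formation by insertion of magnesium into the benzylic C–Cl bond; slow addition of the chloride to a large excess of metal at 0 °C keeps its stationary concentration low and so holds back Wurtz homocoupling. Para-alkoxybenzylmagnesium chlorides are established reagents that are handled as dilute, titrated THF solutions.

Step 7
Reactants: 9 syringaldehyde (4-hydroxy-3,5-dimethoxybenzaldehyde)
Product: 10 4-benzyloxy-3,5-dimethoxybenzaldehyde
Conditions: BnBr (1.2 equiv.), K2CO3 (2 equiv.), DMF, 70 °C
Reagents that add atoms: benzyl bromide, BrCc1ccccc1
Why: Williamson ether synthesis; the phenol lies between two methoxy groups and is more hindered than that of vanillin, hence the larger excess of base and benzyl bromide and the higher temperature.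

Step 8
Reactants: 10 4-benzyloxy-3,5-dimethoxybenzaldehyde
Product: 11 (4-benzyloxy-3,5-dimethoxyphenyl)methanol
Conditions: NaBH4 (0.6 equiv.), MeOH–THF, 0 °C
Reagents that add atoms: none
Why: Borohydride reduction of the aromatic aldehyde, as in step 4; no other group in the molecule is reducible by NaBH4.

Step 9
Reactants: 11 (4-benzyloxy-3,5-dimethoxyphenyl)methanol
Product: 12 4-benzyloxy-3,5-dimethoxybenzyl chloride
Conditions: SOCl2 (1.2 equiv.), CH2Cl2, 0 °C
Reagents that add atoms: thionyl chloride, O=S(Cl)Cl
Why: Deoxychlorination with SOCl2 as in step 5; the three alkoxy groups make this the more easily ionised of the two chlorides, so it is kept cold and dry and carried on at once.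

Step 10
Reactants: 12 4-benzyloxy-3,5-dimethoxybenzyl chloride
Product: 13 4-benzyloxy-3,5-dimethoxybenzylmagnesium chloride (titrated THF solution, used directly)
Conditions: Mg turnings (3 equiv.), THF, start at 23 °C, then 0 °C, slow addition of 12 (final 0.25 M); titration
Reagents that add atoms: magnesium, [Mg]
Why: Grignard reagent formation as in step 6, with the same measures against Wurtz coupling; this reagent is used in excess in step 11, so a moderate titre is acceptable.

Step 11
Reactants: 3 (2R,4R)-1,2:4,5-diepoxypentane, 8 4-benzyloxy-3-methoxybenzylmagnesium chloride, 13 4-benzyloxy-3,5-dimethoxybenzylmagnesium chloride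
Product: 15 (3S,5S)-1-(4-benzyloxy-3-methoxyphenyl)-7-(4-benzyloxy-3,5-dimethoxyphenyl)heptane-3,5-diol, via chloromagnesium epoxy alkoxide 14 (not isolated)
Conditions: 3 (1.0 equiv.), CuI (10 mol%), THF, −40 °C; 8 (0.9 equiv.) over 2 h; then 13 (1.6 equiv.), −40 to 0 °C; aq. NH4Cl
Reagents that add atoms: none
Why: CuI is converted by the benzylmagnesium chloride into a benzylcopper species (monovalent copper) that attacks the unsubstituted CH2 of an oxirane in an SN2 sense, passes through a trivalent copper alkyl and forms the C–C bond by reductive elimination, the oxygen leaving as its chloromagnesium alkoxide, so that copper turns over and the event is repeated at the second oxirane. The closest known reaction type is the copper-catalysed terminal opening of monosubstituted epoxides by Grignard reagents, which has been shown on this bis-epoxide with one nucleophile after another; here the intermediate 14 is simply left in the flask. No ring is closed and no stereocentre is created: the C–O bonds at C3 and C5 are never broken, so the (2R,4R) configuration of 3 is carried over and is only renamed (3S,5S) because each new CH2CH2Ar arm ranks below the central CH2. Regioselectivity is secured by the steric bias of a monosubstituted oxirane towards a soft organocopper nucleophile at low temperature. The C2 symmetry of 3 makes its two oxiranes homotopic, so the first benzyl group gives the single mono-adduct 14 whichever end it attacks, and the arms are told apart only by the order of addition; 8, the reagent with the more reliable titre, is added first. The substrate cannot supply selectivity for mono- against double opening by 8, since the oxirane of 14 is about as reactive as those of 3; this is handled by making 8 the limiting reagent, adding it slowly to cold, dilute 3 so that 3 is always in excess, and then consuming every remaining oxirane with an excess of 13. On a purely statistical basis about half of 3 can end as 15, the rest as the two symmetric bis-adducts, which carry two and four methoxy groups against three in 15 and should therefore separate on silica. Chloride as the counter-ion together with copper catalysis keeps halohydrin formation by MgCl2 in the background.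

Step 12
Reactants: 15 (3S,5S)-1-(4-benzyloxy-3-methoxyphenyl)-7-(4-benzyloxy-3,5-dimethoxyphenyl)heptane-3,5-diol
Product: 16 (3S,5S)-1-(4-hydroxy-3-methoxyphenyl)-7-(4-hydroxy-3,5-dimethoxyphenyl)heptane-3,5-diol
Conditions: H2 (1 bar), 10% Pd/C, EtOAc–MeOH, 23 °C
Reagents that add atoms: none
Why: Hydrogenolysis of the two aryl benzyl ethers over Pd/C; the chain has no benzylic C–O bond (the carbinols sit at C3 and C5), so only the O–CH2Ph bonds are cleaved and the stereocentres are not touched. The neutral conditions spare the oxidation-prone syringol.

## Compound list

1 | 1,5-dichloropentane-2,4-dione | ClCC(=O)CC(=O)CCl | starting material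
2 | (2R,4R)-1,5-dichloropentane-2,4-diol | ClC[C@H](O)C[C@@H](O)CCl | intermediate
3 | (2R,4R)-1,2:4,5-diepoxypentane | C1O[C@@H]1C[C@@H]1CO1 | intermediate
4 | vanillin (4-hydroxy-3-methoxybenzaldehyde) | COc1cc(C=O)ccc1O | starting material
5 | 4-benzyloxy-3-methoxybenzaldehyde | COc1cc(C=O)ccc1OCc1ccccc1 | intermediate
6 | (4-benzyloxy-3-methoxyphenyl)methanol | COc1cc(CO)ccc1OCc1ccccc1 | intermediate
7 | 4-benzyloxy-3-methoxybenzyl chloride | COc1cc(CCl)ccc1OCc1ccccc1 | intermediate
8 | 4-benzyloxy-3-methoxybenzylmagnesium chloride | COc1cc(C[Mg]Cl)ccc1OCc1ccccc1 | intermediate
9 | syringaldehyde (4-hydroxy-3,5-dimethoxybenzaldehyde) | COc1cc(C=O)cc(OC)c1O | starting material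
10 | 4-benzyloxy-3,5-dimethoxybenzaldehyde | COc1cc(C=O)cc(OC)c1OCc1ccccc1 | intermediate
11 | (4-benzyloxy-3,5-dimethoxyphenyl)methanol | COc1cc(CO)cc(OC)c1OCc1ccccc1 | intermediate
12 | 4-benzyloxy-3,5-dimethoxybenzyl chloride | COc1cc(CCl)cc(OC)c1OCc1ccccc1 | intermediate
13 | 4-benzyloxy-3,5-dimethoxybenzylmagnesium chloride | COc1cc(C[Mg]Cl)cc(OC)c1OCc1ccccc1 | intermediate
14 | chloromagnesium (2S)-4-(4-benzyloxy-3-methoxyphenyl)-1-[(2R)-oxiran-2-yl]butan-2-olate (formed in the flask, not isolated) | COc1cc(CC[C@H](O[Mg]Cl)C[C@@H]2CO2)ccc1OCc1ccccc1 | intermediate
15 | (3S,5S)-1-(4-benzyloxy-3-methoxyphenyl)-7-(4-benzyloxy-3,5-dimethoxyphenyl)heptane-3,5-diol | COc1cc(CC[C@H](O)C[C@@H](O)CCc2cc(OC)c(OCc3ccccc3)c(OC)c2)ccc1OCc1ccccc1 | intermediate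
16 | (3S,5S)-1-(4-hydroxy-3-methoxyphenyl)-7-(4-hydroxy-3,5-dimethoxyphenyl)heptane-3,5-diol | COc1cc(CC[C@H](O)C[C@@H](O)CCc2cc(OC)c(O)c(OC)c2)ccc1O | target

## Step count and risks

Total: 12 steps. Longest linear sequence: 6 steps (4 → 5 → 6 → 7 → 8 → 15 → 16; the syringyl branch 9 → 10 → 11 → 12 → 13 → 15 → 16 is equally long; the bis-epoxide branch 1 → 2 → 3 → 15 → 16 has four).

Least certain steps:

**Step 11 (key step).** The most likely failure is loss of control over mono- against double opening in the first stage: 8 adds to the alkoxide 14 while unreacted 3 is still present. An uncertain titre of 8 and competing opening of the oxirane by chloride would make this worse, and 15 would become the minor part of a mixture of three closely related diols. Fallback: the two openings are separated. Starting from 3 (threefold excess) and 8, the first copper-catalysed opening is run alone. The volatile excess of 3 is recovered by distillation, and the epoxy alcohol (2S)-4-(4-benzyloxy-3-methoxyphenyl)-1-[(2R)-oxiran-2-yl]butan-2-ol F1 is purified by chromatography. F1 is then opened with 13 (2.2 equiv., the first equivalent serving as base for the hydroxyl group) and CuI, and the route is rejoined at 15. The bis-syringyl adduct can then no longer form, and the bis-guaiacyl adduct is suppressed by the excess of 3.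

**Step 10.** The most likely failure is Wurtz homocoupling during magnesium insertion, the electron-rich chloride 12 reacting with Grignard reagent already formed, together with solvolytic loss of the labile chloride; the result would be a weak solution of uncertain titre. Fallback: the benzylic anion is generated with no benzylic halide beside it. From 12, displacement with Bu3SnLi gives tributyl(4-benzyloxy-3,5-dimethoxybenzyl)stannane F2. Tin–lithium exchange with n-BuLi in THF at −78 °C gives 4-benzyloxy-3,5-dimethoxybenzyllithium F3, and addition of MgCl2 converts it into 13, where the route is rejoined.

**Step 6.** The hazard is the same homocoupling during insertion, here more damaging because 8 is the limiting reagent of step 11 and its titre fixes the product distribution. Fallback: from 7, displacement with Bu3SnLi gives tributyl(4-benzyloxy-3-methoxybenzyl)stannane F4, exchange with n-BuLi at −78 °C gives 4-benzyloxy-3-methoxybenzyllithium F5, and MgCl2 converts it into 8, where the route is rejoined.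

**Step 1.** Possible failures are incomplete stereocontrol (syn diol or minor enantiomer not fully removed on recrystallisation), partial hydrodechlorination at the elevated temperature and pressure, or a sense of induction opposite to the one assumed. Fallback without catalyst-controlled reduction: from 1, NaBH4 in methanol gives 1,5-dichloropentane-2,4-diol (mixture of stereoisomers) F6, and KOH in Et2O closes it to 1,2:4,5-diepoxypentane (mixture of stereoisomers) F7. Jacobsen hydrolytic kinetic resolution with (R,R)-(salen)Co(OAc) (trivalent cobalt) and about one equivalent of water then hydrolyses every oxirane of (S) configuration. The meso and (2S,4S) isomers become non-volatile hydrolysis products and only 3 distils, which rejoins the route at 3. At most a quarter of F7 can be recovered, but both oxiranes of a molecule must pass the same filter, which should leave 3 very highly enriched.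

## Further compounds

F1 | step 11 | (2S)-4-(4-benzyloxy-3-methoxyphenyl)-1-[(2R)-oxiran-2-yl]butan-2-ol | COc1cc(CC[C@H](O)C[C@@H]2CO2)ccc1OCc1ccccc1
F2 | step 10 | tributyl(4-benzyloxy-3,5-dimethoxybenzyl)stannane | CCCC[Sn](CCCC)(CCCC)Cc1cc(OC)c(OCc2ccccc2)c(OC)c1
F3 | step 10 | 4-benzyloxy-3,5-dimethoxybenzyllithium | [Li]Cc1cc(OC)c(OCc2ccccc2)c(OC)c1
F4 | step 6 | tributyl(4-benzyloxy-3-methoxybenzyl)stannane | CCCC[Sn](CCCC)(CCCC)Cc1ccc(OCc2ccccc2)c(OC)c1
F5 | step 6 | 4-benzyloxy-3-methoxybenzyllithium | [Li]Cc1ccc(OCc2ccccc2)c(OC)c1
F6 | step 1 | 1,5-dichloropentane-2,4-diol (mixture of stereoisomers) | ClCC(O)CC(O)CCl
F7 | step 1 | 1,2:4,5-diepoxypentane (mixture of stereoisomers) | C1OC1CC1CO1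
A1 | alternative 1 | acetonide of (3S,5S)-1-(4-benzyloxy-3-methoxyphenyl)-7-(4-hydroxy-3,5-dimethoxyphenyl)heptane-3,5-diol | COc1cc(CC[C@H](OC(C)(C)O2)C[C@@H]2CCc3cc(OC)c(O)c(OC)c3)ccc1OCc1ccccc1
A2 | alternative 1 | 3-(dimethylamino)-2-{2-[(4S,6S)-6-[2-(4-benzyloxy-3-methoxyphenyl)ethyl]-2,2-dimethyl-1,3-dioxan-4-yl]ethyl}prop-2-enal | COc1cc(CC[C@H](OC(C)(C)O2)C[C@@H]2CCC(C=O)=CN(C)C)ccc1OCc1ccccc1
A3 | alternative 1 | 1,3-dimethoxyacetone | COCC(=O)COC
A4 | alternative 2 | racemic (E)-1-(4-benzyloxy-3-methoxyphenyl)-7-(4-benzyloxy-3,5-dimethoxyphenyl)hept-3-en-5-ol | COc1cc(CC/C=C/C(O)CCc2cc(OC)c(OCc3ccccc3)c(OC)c2)ccc1OCc1ccccc1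
A5 | alternative 2 | (3S,4S,5S)-3,4-epoxy-1-(4-benzyloxy-3-methoxyphenyl)-7-(4-benzyloxy-3,5-dimethoxyphenyl)heptan-5-ol | COc1cc(CC[C@@H]2O[C@H]2[C@@H](O)CCc3cc(OC)c(OCc4ccccc4)c(OC)c3)ccc1OCc1ccccc1
A6 | alternative 3 | 1-(4-benzyloxy-3-methoxyphenyl)-7-(4-benzyloxy-3,5-dimethoxyphenyl)heptane-3,5-dione | COc1cc(CCC(=O)CC(=O)CCc2cc(OC)c(OCc3ccccc3)c(OC)c2)ccc1OCc1ccccc1
A7 | alternative 3 | 1-[3-(4-benzyloxy-3-methoxyphenyl)propanoyl]imidazole | COc1cc(CCC(=O)n2ccnc2)ccc1OCc1ccccc1
A8 | alternative 3 | 1-[3-(4-benzyloxy-3,5-dimethoxyphenyl)propanoyl]imidazole | COc1cc(CCC(=O)n2ccnc2)cc(OC)c1OCc1ccccc1
A9 | alternative 3 | malonic acid | OC(=O)CC(=O)O
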